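**Retrosynthetic overview**

1. The target is a (2S)-2,7,8-trimethylchroman-6-ol whose all-E side chain (C1' on C2 through C33') carries a tertiary allylic alcohol at C24' (S). The chain is cut at the C10'–C11' single bond into a silyl-protected chroman carboxylic acid (C1'–C10' plus CO2H) and an (E)-alkenyl iodide (C11'–C33'), joined by a nickel-electrocatalytic decarboxylative alkenylation.
2. The enabling feature is the head-to-tail 1,5-diene repeat. C10' is a stereochemically blank CH2 two bonds from the alkene carbon C8', so it can be the α-carbon of a 4-methylalk-4-enoic acid and become a primary radical on loss of CO2. C11' is the CH end of the trisubstituted (E)-alkene C11'=C12', so it can enter as a configurationally stable (E)-2-methylalk-1-enyl iodide.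
3. The two tertiary C–O stereocentres (chroman C2 and C24') have the same spatial sense. Both come from one Sharpless epoxidation of (2E,6E)-farnesol: (S)-nerolidol for the chroman half and the corresponding (S)-propargylic alcohol for the carbinol half.
4. Rings: the benzene ring is bought as 1,4-dimethoxy-2,3-dimethylbenzene and attached to nerolidol by hydroboration and Suzuki–Miyaura coupling. The dihydropyran ring is formed afterwards, at the aryl C8a–O bond, by reductive cyclisation of the hydroxy-quinone, so the C2–O bond is never broken.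
5. Chain: each half is extended at its terminal (E)-methyl group after SeO2 oxidation (acetic acid dianion on the chroman side; alkyne allylation then trans-hydroalumination for the C22'=C23'/C24' unit). The alkenyl iodide comes from (E)-geranylacetone by alkyne methylalumination.

Key step: step 19

Remark on the chemistry: the SMILES encodes (S) at the chroman carbon C2 and (S) at C24'; the route is built for exactly this pair.
Assumption: (2E,6E)-farnesol, (E)-geranylacetone and 1,4-dimethoxy-2,3-dimethylbenzene are bought as single isomers.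

**Route**

Step 1
Reactants: 1 (2E,6E)-farnesol
Product: 2 (2S,3S)-2,3-epoxyfarnesol
Conditions: Ti(OiPr)4 (cat.), L-(+)-diethyl tartrate (cat.), t-BuOOH, 4 Å molecular sieves, CH2Cl2, −20 °C
Reagents that add atoms: tert-butyl hydroperoxide, CC(C)(C)OO
Why: Sharpless asymmetric epoxidation acts only on the allylic C2=C3 alkene, and with L-(+)-diethyl tartrate an (E)-allylic alcohol should be oxidised on the face that gives the (2S,3S)-epoxide, so the tertiary C3–O centre (later C2 of the chroman and C24' of the chain) is set here by the catalyst.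

Step 2
Reactants: 2 (2S,3S)-2,3-epoxyfarnesol
Product: 4 (3S,6E)-nerolidol, via epoxy iodide 3 (not isolated)
Conditions: PPh3, I2, imidazole, THF, 0 °C; then Zn dust, EtOH, reflux
Reagents that add atoms: none
Why: Appel-type iodination of the primary alcohol, then zinc insertion into the C–I bond with β-elimination that opens the epoxide (reductive elimination of a 2,3-epoxy iodide), should give the tertiary allylic alcohol without touching the C3–O bond, so C3 stays (S).

Step 3
Reactants: 2 (2S,3S)-2,3-epoxyfarnesol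
Product: 5 (2R,3S)-2-(chloromethyl)-3-methyl-3-[(3E)-4,8-dimethylnona-3,7-dien-1-yl]oxirane
Conditions: PPh3, CCl4, NaHCO3, reflux
Reagents that add atoms: carbon tetrachloride, ClC(Cl)(Cl)Cl
Why: Appel chlorination of the primary epoxy alcohol under buffered neutral conditions should leave the epoxide and both stereocentres untouched (the descriptor at C2 changes only because chlorine raises the priority of C1).

Step 4
Reactants: 5 (2R,3S)-2-(chloromethyl)-3-methyl-3-[(3E)-4,8-dimethylnona-3,7-dien-1-yl]oxirane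
Product: 6 (3S,6E)-3,7,11-trimethyldodeca-6,10-dien-1-yn-3-ol
Conditions: n-BuLi (3.2 equiv), THF, −40 °C; then aq. NH4Cl
Reagents that add atoms: none
Why: Base-induced conversion of a 2,3-epoxy chloride into a propargylic alcohol (deprotonation at C1 with epoxide opening, then dehydrochlorination of the chloroalkene) should deliver the terminal alkyne with the C3–O bond and its (S) configuration intact.

Step 5
Reactants: 7 1,4-dimethoxy-2,3-dimethylbenzene
Product: 8 1-bromo-2,5-dimethoxy-3,4-dimethylbenzene
Conditions: N-bromosuccinimide (1.0 equiv), MeCN, 0 °C to rt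
Reagents that add atoms: N-bromosuccinimide, O=C1CCC(=O)N1Br
Why: Electrophilic aromatic bromination of the electron-rich arene, whose two free positions are equivalent, should stop at the monobromide because the first bromine deactivates the ring.

Step 6
Reactants: 4 (3S,6E)-nerolidol; 8 1-bromo-2,5-dimethoxy-3,4-dimethylbenzene
Product: 10 (3S,6E)-1-(2,5-dimethoxy-3,4-dimethylphenyl)-3,7,11-trimethyldodeca-6,10-dien-3-ol, via alkylborane 9 (not isolated)
Conditions: 9-borabicyclo[3.3.1]nonane (2.2 equiv), THF, 0 °C to rt; then 8, Pd(dppf)Cl2 (cat.), 3 M aq. NaOH, THF, 65 °C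
Reagents that add atoms: none
Why: 9-Borabicyclo[3.3.1]nonane hydroborates only the monosubstituted alkene in the anti-Markovnikov sense, and the primary alkylborane should then undergo B-alkyl Suzuki–Miyaura coupling with the aryl bromide, which forms the future C4–C4a bond without involving the stereocentre.

Step 7
Reactants: 10 (3S,6E)-1-(2,5-dimethoxy-3,4-dimethylphenyl)-3,7,11-trimethyldodeca-6,10-dien-3-ol
Product: 11 2-[(3S,6E)-3-hydroxy-3,7,11-trimethyldodeca-6,10-dien-1-yl]-5,6-dimethylcyclohexa-2,5-diene-1,4-dione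
Conditions: (NH4)2Ce(NO3)6 (2.5 equiv), MeCN/H2O, 0 °C
Reagents that add atoms: water, O
Why: Oxidative demethylation of a 1,4-dimethoxyarene by (NH4)2Ce(NO3)6 should give the para-quinone under conditions that polyprenyl chains and tertiary alcohols normally tolerate.

Step 8
Reactants: 11 2-[(3S,6E)-3-hydroxy-3,7,11-trimethyldodeca-6,10-dien-1-yl]-5,6-dimethylcyclohexa-2,5-diene-1,4-dione
Product: 13 (2S)-2-[(3E)-4,8-dimethylnona-3,7-dien-1-yl]-2,7,8-trimethylchroman-6-ol, via cyclic methyl ketal 12 (not isolated)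
Conditions: p-TsOH·H2O (cat.), HC(OMe)3, MeOH, rt; then L-ascorbic acid, rt, under argon
Reagents that add atoms: none
Why: This is a reductive cyclisation of a γ-hydroxyalkyl quinone in which the tertiary hydroxyl adds 6-exo-trig to the neighbouring carbonyl, acid and methanol turn the hemiketal into the 8a-methoxy ketal (a tocopherone-type quinone monoketal), and ascorbic acid, too weak a reductant for the open trialkylquinone, reduces the derived oxocarbenium ion to the aromatic chromanol, so the ring closes at the aryl C8a–O bond, the C2–O bond is never broken and C2 stays (S).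

Step 9
Reactants: 13 (2S)-2-[(3E)-4,8-dimethylnona-3,7-dien-1-yl]-2,7,8-trimethylchroman-6-ol
Product: 14 tert-butyl({(2S)-2-[(3E)-4,8-dimethylnona-3,7-dien-1-yl]-2,7,8-trimethylchroman-6-yl}oxy)dimethylsilane
Conditions: TBSCl, imidazole, DMF, rt
Reagents that add atoms: tert-butyldimethylsilyl chloride, CC(C)(C)[Si](C)(C)Cl
Why: Silylation of the phenol masks the easily oxidised 6-hydroxychroman for the oxidative and basic steps that follow.

Step 10
Reactants: 14 tert-butyl({(2S)-2-[(3E)-4,8-dimethylnona-3,7-dien-1-yl]-2,7,8-trimethylchroman-6-yl}oxy)dimethylsilane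
Product: 15 (2E,6E)-9-[(2S)-6-{[tert-butyl(dimethyl)silyl]oxy}-2,7,8-trimethylchroman-2-yl]-2,6-dimethylnona-2,6-dien-1-ol
Conditions: SeO2 (cat.), salicylic acid (cat.), t-BuOOH, CH2Cl2, rt
Reagents that add atoms: tert-butyl hydroperoxide, CC(C)(C)OO (oxygen passed on through SeO2, O=[Se]=O)
Why: Catalytic SeO2 allylic oxidation (ene reaction then [2,3]-shift) should attack the most accessible terminal gem-dimethyl alkene at its (E)-methyl group, giving the (E)-allylic alcohol and so fixing the C7'=C8' geometry.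

Step 11
Reactants: 15 (2E,6E)-9-[(2S)-6-{[tert-butyl(dimethyl)silyl]oxy}-2,7,8-trimethylchroman-2-yl]-2,6-dimethylnona-2,6-dien-1-ol
Product: 16 tert-butyl({(2S)-2-[(3E,7E)-9-bromo-4,8-dimethylnona-3,7-dien-1-yl]-2,7,8-trimethylchroman-6-yl}oxy)dimethylsilane
Conditions: CBr4, PPh3, CH2Cl2, 0 °C
Reagents that add atoms: carbon tetrabromide, BrC(Br)(Br)Br
Why: Appel bromination should convert the primary allylic alcohol into the bromide at low temperature with retention of the alkene geometry.

Step 12
Reactants: 16 tert-butyl({(2S)-2-[(3E,7E)-9-bromo-4,8-dimethylnona-3,7-dien-1-yl]-2,7,8-trimethylchroman-6-yl}oxy)dimethylsilane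
Product: 17 (4E,8E)-11-[(2S)-6-{[tert-butyl(dimethyl)silyl]oxy}-2,7,8-trimethylchroman-2-yl]-4,8-dimethylundeca-4,8-dienoic acid
Conditions: AcOH, LiN(iPr)2 (2.1 equiv per AcOH), THF/DMPU, 0 to 35 °C; then 16, 0 °C to rt; dilute HCl work-up
Reagents that add atoms: acetic acid, CC(=O)O (used as its dilithium dianion)
Why: SN2 alkylation of the acetic acid dianion at the unhindered primary allylic carbon adds C10' and the carboxyl carbon and should give the 4-methylalk-4-enoic acid directly, with no ester hydrolysis that would endanger the aryl silyl ether.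

Step 13
Reactants: 18 (E)-geranylacetone
Product: 20 (5E)-6,10-dimethylundeca-5,9-dien-1-yne, via enol phosphate 19 (not isolated)
Conditions: LiN(iPr)2 (1.05 equiv), THF, −78 °C; ClP(O)(OEt)2; then LiN(iPr)2 (2.3 equiv), −78 °C to rt
Reagents that add atoms: none
Why: Kinetic deprotonation of the methyl ketone, O-phosphorylation and base-induced elimination of diethyl phosphate (methyl ketone to terminal alkyne through the enol phosphate) should give the 1,5-enyne without moving the (E)-alkene.

Step 14
Reactants: 20 (5E)-6,10-dimethylundeca-5,9-dien-1-yne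
Product: 22 (1E,5E)-1-iodo-2,6,10-trimethylundeca-1,5,9-triene, via alkenylalane 21 (not isolated)
Conditions: Me3Al (2 equiv), Cp2ZrCl2 (0.25 equiv), CH2Cl2, rt; then I2, THF, −30 to 0 °C
Reagents that add atoms: trimethylaluminium, C[Al](C)C; iodine, II
Why: Zirconium-catalysed carboalumination (Negishi methylalumination) adds methyl and aluminium syn across the terminal alkyne with methyl on the internal carbon, and iodinolysis of the C–Al bond with retention should give the (E)-2-methylalk-1-enyl iodide, which fixes the C11'=C12' geometry.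

Step 15
Reactants: 22 (1E,5E)-1-iodo-2,6,10-trimethylundeca-1,5,9-triene
Product: 23 (2E,6E,10E)-11-iodo-2,6,10-trimethylundeca-2,6,10-trien-1-ol
Conditions: SeO2 (cat.), salicylic acid (cat.), t-BuOOH, CH2Cl2, rt
Reagents that add atoms: tert-butyl hydroperoxide, CC(C)(C)OO (oxygen passed on through SeO2, O=[Se]=O)
Why: SeO2 allylic oxidation should again select the (E)-methyl group of the terminal gem-dimethyl alkene, the electron-poor iodoalkene being the least reactive of the three alkenes, and so fixes the C19'=C20' geometry.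

Step 16
Reactants: 23 (2E,6E,10E)-11-iodo-2,6,10-trimethylundeca-2,6,10-trien-1-ol
Product: 24 (1E,5E,9E)-11-bromo-1-iodo-2,6,10-trimethylundeca-1,5,9-triene
Conditions: CBr4, PPh3, CH2Cl2, 0 °C
Reagents that add atoms: carbon tetrabromide, BrC(Br)(Br)Br
Why: Appel bromination of the primary allylic alcohol should proceed with retention of alkene geometry and leave the alkenyl iodide untouched.

Step 17
Reactants: 6 (3S,6E)-3,7,11-trimethyldodeca-6,10-dien-1-yn-3-ol; 24 (1E,5E,9E)-11-bromo-1-iodo-2,6,10-trimethylundeca-1,5,9-triene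
Product: 25 (1E,5E,9E,14S,17E)-1-iodo-2,6,10,14,18,22-hexamethyltricosa-1,5,9,17,21-pentaen-12-yn-14-ol
Conditions: CuI (1 equiv), NaI, K2CO3, DMF, rt
Reagents that add atoms: none
Why: Copper-mediated coupling of the terminal alkyne with the primary allylic bromide under mild carbonate conditions should form the C21'–C22' bond by direct substitution at the unhindered CH2, tolerate the free tertiary hydroxyl and leave the alkenyl iodide untouched at room temperature.

Step 18
Reactants: 25 (1E,5E,9E,14S,17E)-1-iodo-2,6,10,14,18,22-hexamethyltricosa-1,5,9,17,21-pentaen-12-yn-14-ol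
Product: 26 (1E,5E,9E,12E,14S,17E)-1-iodo-2,6,10,14,18,22-hexamethyltricosa-1,5,9,12,17,21-hexaen-14-ol
Conditions: NaAlH2(OCH2CH2OMe)2 (3 equiv), THF, 0 °C to rt; then aq. potassium sodium tartrate
Reagents that add atoms: none
Why: Hydroxyl-directed trans-hydroalumination of the propargylic alcohol (hydride delivered inside the alkoxyaluminate, then protonolysis of the C–Al bond) should give only the (E)-C22'=C23' alkene, while the isolated alkenes and, at or below room temperature, the alkenyl iodide are not reduced.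

Step 19
Reactants: 17 (4E,8E)-11-[(2S)-6-{[tert-butyl(dimethyl)silyl]oxy}-2,7,8-trimethylchroman-2-yl]-4,8-dimethylundeca-4,8-dienoic acid; 26 (1E,5E,9E,12E,14S,17E)-1-iodo-2,6,10,14,18,22-hexamethyltricosa-1,5,9,12,17,21-hexaen-14-ol
Product: 28 6-O-tert-butyldimethylsilyl ether of the target, via N-acyloxyphthalimide 27 (not isolated)
Conditions: 17 (1.5 equiv), N-hydroxyphthalimide, N,N'-diisopropylcarbodiimide, DMF, rt; then 26, NiCl2·6H2O (20 mol %), 2,2'-bipyridine (20 mol %), AgNO3 (0.3 equiv), LiCl, DMF/THF, Mg anode, reticulated vitreous carbon cathode, constant current, rt, undivided cell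
Reagents that add atoms: none
Why: Cathodically generated low-valent nickel–bipyridine should insert into the C–I bond of 26 with retention, the redox-active ester 27 should accept one electron and lose phthalimide anion and CO2 to give the primary C10' radical, and capture of that radical at nickel followed by reductive elimination forms the C10'–C11' bond. The closest known reaction type is the silver-assisted nickel-electrocatalytic decarboxylative alkenylation of N-acyloxyphthalimides with (E)-2-methylalk-1-enyl iodides, an electrochemical cross-electrophile coupling already used to build head-to-tail polyprenoid chains. No ring is closed and no stereocentre is made; C2 and C24' lie far from the reacting carbons and are carried through unchanged. The step needs retention of the (E) geometry at C11'=C12', which the configurational stability of the alkenylnickel intermediate secures. It also needs the homoallylic C10' radical to be captured before reversible 3-exo closure onto C8'=C7' can scramble that alkene, which the fast radical capture by nickel and the strongly favoured reopening of the cyclopropylcarbinyl radical secure. The free tertiary allylic alcohol and the aryl silyl ether should be inert under the neutral reductive conditions, and the excess of acid with a sacrificial Mg anode should hold back homocoupling and protodeiodination of 26.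

Step 20
Reactants: 28 6-O-tert-butyldimethylsilyl ether of the target
Product: 29 (2S)-2-[(3E,7E,11E,15E,19E,22E,24S,27E)-24-hydroxy-4,8,12,16,20,24,28,32-octamethyltritriaconta-3,7,11,15,19,22,27,31-octaen-1-yl]-2,7,8-trimethylchroman-6-ol (the target)
Conditions: Bu4NF, AcOH, THF, 0 °C, under argon
Reagents that add atoms: none
Why: Fluoride-mediated desilylation should cleave the aryl silyl ether (buffered with AcOH so that the air-sensitive phenoxide is not exposed) and leave the tertiary allylic alcohol, the skipped diene and all alkenes untouched.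

**Compound list**

1 | (2E,6E)-farnesol | CC(C)=CCC/C(C)=C/CC/C(C)=C/CO | starting material
2 | (2S,3S)-2,3-epoxyfarnesol | CC(C)=CCC/C(C)=C/CC[C@]1(C)O[C@H]1CO | intermediate
3 | (2R,3S)-2-(iodomethyl)-3-methyl-3-[(3E)-4,8-dimethylnona-3,7-dien-1-yl]oxirane | CC(C)=CCC/C(C)=C/CC[C@]1(C)O[C@H]1CI | intermediate
4 | (3S,6E)-nerolidol | CC(C)=CCC/C(C)=C/CC[C@](C)(O)C=C | intermediate
5 | (2R,3S)-2-(chloromethyl)-3-methyl-3-[(3E)-4,8-dimethylnona-3,7-dien-1-yl]oxirane | CC(C)=CCC/C(C)=C/CC[C@]1(C)O[C@H]1CCl | intermediate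
6 | (3S,6E)-3,7,11-trimethyldodeca-6,10-dien-1-yn-3-ol | CC(C)=CCC/C(C)=C/CC[C@](C)(O)C#C | intermediate
7 | 1,4-dimethoxy-2,3-dimethylbenzene | COc1ccc(OC)c(C)c1C | starting material
8 | 1-bromo-2,5-dimethoxy-3,4-dimethylbenzene | COc1cc(Br)c(OC)c(C)c1C | intermediate
9 | (3R,6E)-1-(9-borabicyclo[3.3.1]nonan-9-yl)-3,7,11-trimethyldodeca-6,10-dien-3-ol | CC(C)=CCC/C(C)=C/CC[C@](C)(O)CCB1C2CCCC1CCC2 | intermediate
10 | (3S,6E)-1-(2,5-dimethoxy-3,4-dimethylphenyl)-3,7,11-trimethyldodeca-6,10-dien-3-ol | CC(C)=CCC/C(C)=C/CC[C@](C)(O)CCc1cc(OC)c(C)c(C)c1OC | intermediate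
11 | 2-[(3S,6E)-3-hydroxy-3,7,11-trimethyldodeca-6,10-dien-1-yl]-5,6-dimethylcyclohexa-2,5-diene-1,4-dione | CC(C)=CCC/C(C)=C/CC[C@](C)(O)CCC1=CC(=O)C(C)=C(C)C1=O | intermediate
12 | (2S)-8a-methoxy-2,7,8-trimethyl-2-[(3E)-4,8-dimethylnona-3,7-dien-1-yl]-2,3,4,8a-tetrahydro-6H-chromen-6-one (both C8a epimers) | CC(C)=CCC/C(C)=C/CC[C@@]1(C)CCC2=CC(=O)C(C)=C(C)C2(OC)O1 | intermediate
13 | (2S)-2-[(3E)-4,8-dimethylnona-3,7-dien-1-yl]-2,7,8-trimethylchroman-6-ol | CC(C)=CCC/C(C)=C/CC[C@@]1(C)CCc2cc(O)c(C)c(C)c2O1 | intermediate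
14 | tert-butyl({(2S)-2-[(3E)-4,8-dimethylnona-3,7-dien-1-yl]-2,7,8-trimethylchroman-6-yl}oxy)dimethylsilane | CC(C)=CCC/C(C)=C/CC[C@@]1(C)CCc2cc(O[Si](C)(C)C(C)(C)C)c(C)c(C)c2O1 | intermediate
15 | (2E,6E)-9-[(2S)-6-{[tert-butyl(dimethyl)silyl]oxy}-2,7,8-trimethylchroman-2-yl]-2,6-dimethylnona-2,6-dien-1-ol | OC/C(C)=C/CC/C(C)=C/CC[C@@]1(C)CCc2cc(O[Si](C)(C)C(C)(C)C)c(C)c(C)c2O1 | intermediate
16 | tert-butyl({(2S)-2-[(3E,7E)-9-bromo-4,8-dimethylnona-3,7-dien-1-yl]-2,7,8-trimethylchroman-6-yl}oxy)dimethylsilane | BrC/C(C)=C/CC/C(C)=C/CC[C@@]1(C)CCc2cc(O[Si](C)(C)C(C)(C)C)c(C)c(C)c2O1 | intermediate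
17 | (4E,8E)-11-[(2S)-6-{[tert-butyl(dimethyl)silyl]oxy}-2,7,8-trimethylchroman-2-yl]-4,8-dimethylundeca-4,8-dienoic acid | OC(=O)CC/C(C)=C/CC/C(C)=C/CC[C@@]1(C)CCc2cc(O[Si](C)(C)C(C)(C)C)c(C)c(C)c2O1 | intermediate
18 | (E)-geranylacetone, (5E)-6,10-dimethylundeca-5,9-dien-2-one | CC(C)=CCC/C(C)=C/CCC(C)=O | starting material
19 | diethyl (5E)-6,10-dimethylundeca-1,5,9-trien-2-yl phosphate | CC(C)=CCC/C(C)=C/CCC(=C)OP(=O)(OCC)OCC | intermediate
20 | (5E)-6,10-dimethylundeca-5,9-dien-1-yne | CC(C)=CCC/C(C)=C/CCC#C | intermediate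
21 | dimethyl[(1E,5E)-2,6,10-trimethylundeca-1,5,9-trien-1-yl]alane | CC(C)=CCC/C(C)=C/CC/C(C)=C/[Al](C)C | intermediate
22 | (1E,5E)-1-iodo-2,6,10-trimethylundeca-1,5,9-triene | CC(C)=CCC/C(C)=C/CC/C(C)=C/I | intermediate
23 | (2E,6E,10E)-11-iodo-2,6,10-trimethylundeca-2,6,10-trien-1-ol | OC/C(C)=C/CC/C(C)=C/CC/C(C)=C/I | intermediate
24 | (1E,5E,9E)-11-bromo-1-iodo-2,6,10-trimethylundeca-1,5,9-triene | BrC/C(C)=C/CC/C(C)=C/CC/C(C)=C/I | intermediate
25 | (1E,5E,9E,14S,17E)-1-iodo-2,6,10,14,18,22-hexamethyltricosa-1,5,9,17,21-pentaen-12-yn-14-ol | CC(C)=CCC/C(C)=C/CC[C@](C)(O)C#CC/C(C)=C/CC/C(C)=C/CC/C(C)=C/I | intermediate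
26 | (1E,5E,9E,12E,14S,17E)-1-iodo-2,6,10,14,18,22-hexamethyltricosa-1,5,9,12,17,21-hexaen-14-ol | CC(C)=CCC/C(C)=C/CC[C@](C)(O)/C=C/C/C(C)=C/CC/C(C)=C/CC/C(C)=C/I | intermediate
27 | 1,3-dioxoisoindolin-2-yl (4E,8E)-11-[(2S)-6-{[tert-butyl(dimethyl)silyl]oxy}-2,7,8-trimethylchroman-2-yl]-4,8-dimethylundeca-4,8-dienoate | O=C1c2ccccc2C(=O)N1OC(=O)CC/C(C)=C/CC/C(C)=C/CC[C@@]3(C)CCc4cc(O[Si](C)(C)C(C)(C)C)c(C)c(C)c4O3 | intermediate
28 | 6-O-tert-butyldimethylsilyl ether of the target | CC(C)=CCC/C(C)=C/CC[C@](C)(O)/C=C/C/C(C)=C/CC/C(C)=C/CC/C(C)=C/CC/C(C)=C/CC/C(C)=C/CC[C@@]1(C)CCc2cc(O[Si](C)(C)C(C)(C)C)c(C)c(C)c2O1 | intermediate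
29 | (2S)-2-[(3E,7E,11E,15E,19E,22E,24S,27E)-24-hydroxy-4,8,12,16,20,24,28,32-octamethyltritriaconta-3,7,11,15,19,22,27,31-octaen-1-yl]-2,7,8-trimethylchroman-6-ol | CC(C)=CCC/C(C)=C/CC[C@](C)(O)/C=C/C/C(C)=C/CC/C(C)=C/CC/C(C)=C/CC/C(C)=C/CC/C(C)=C/CC[C@@]1(C)CCc2cc(O)c(C)c(C)c2O1 | target

**Totals and risks**

Total step count: 20.
Longest linear sequence: 11 steps (steps 1, 2, 6, 7, 8, 9, 10, 11, 12, 19, 20).

Steps most likely to fail:

Step 8. The hemiketal and ketal equilibria may stay on the side of the open hydroxy-quinone. Reduction would then give the ring-open hydroquinone, and a later acid closure through a tertiary cation would erode the configuration at C2. The fallback sets out from 10. Anodic methoxylation of the 1,4-dimethoxyarene (Pt anode, KOH, MeOH, constant current, 0 °C) should give the quinone bis-ketal in which the tethered tertiary hydroxyl has closed onto C8a, (2S)-6,6,8a-trimethoxy-2,7,8-trimethyl-2-[(3E)-4,8-dimethylnona-3,7-dien-1-yl]-3,4,6,8a-tetrahydro-2H-chromene F1. Here the C8a–O bond is made irreversibly by oxidation and the carbinol C–O bond is again untouched. Brief treatment with dilute aqueous acetic acid in acetone should hydrolyse only the less hindered dimethyl ketal at C6 to give 12, which is reduced with ascorbic acid as in step 8. The fallback comes back to the route at 13.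

Step 19. Cross-coupling of two lipophilic, high-mass partners may lose out to reductive dimerisation or protodeiodination of the alkenyl iodide and to premature reduction of the redox-active ester. The fallback sets out from 17 and forms the same bond by two-electron chemistry. Esterification with N-hydroxypyridine-2-thione (N,N'-dicyclohexylcarbodiimide, CH2Cl2, dark) gives the 2-thioxopyridin-1(2H)-yl ester F2. Photolysis of F2 with CHI3 (Barton decarboxylative iodination) gives tert-butyl({(2S)-2-[(3E,7E)-10-iodo-4,8-dimethyldeca-3,7-dien-1-yl]-2,7,8-trimethylchroman-6-yl}oxy)dimethylsilane F3. Iodine–lithium exchange (t-BuLi, Et2O, −78 °C) and trapping with 9-methoxy-9-borabicyclo[3.3.1]nonane gives the lithium B-alkyl-B-methoxy borate F4. B-alkyl Suzuki–Miyaura coupling of F4 with 26 (Pd(dppf)Cl2, K3PO4, DMF/H2O, rt), which tolerates the free tertiary alcohol, comes back to the route at 28.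

Step 18. Hydride reduction or iodine–aluminium exchange at C11' may compete while the hindered tertiary propargylic alkoxide is slowly hydroaluminated, with loss of the alkenyl iodide. The fallback sets out from 25. Ruthenium-catalysed trans-hydrosilylation of the alkyne ([Cp*Ru(MeCN)3]PF6 cat., (EtO)3SiH, CH2Cl2, 0 °C) should give (1E,5E,9E,12Z,14S,17E)-1-iodo-2,6,10,14,18,22-hexamethyl-12-(triethoxysilyl)tricosa-1,5,9,12,17,21-hexaen-14-ol F5. Protodesilylation with retention (CuI, Bu4NF, THF) then gives the (E)-alkene without any hydride reagent. The fallback comes back to the route at 26.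

Further compounds
F1 | step 8 | (2S)-6,6,8a-trimethoxy-2,7,8-trimethyl-2-[(3E)-4,8-dimethylnona-3,7-dien-1-yl]-3,4,6,8a-tetrahydro-2H-chromene | CC(C)=CCC/C(C)=C/CC[C@@]1(C)CCC2=CC(OC)(OC)C(C)=C(C)C2(OC)O1
F2 | step 19 | 2-thioxopyridin-1(2H)-yl (4E,8E)-11-[(2S)-6-{[tert-butyl(dimethyl)silyl]oxy}-2,7,8-trimethylchroman-2-yl]-4,8-dimethylundeca-4,8-dienoate | S=C1C=CC=CN1OC(=O)CC/C(C)=C/CC/C(C)=C/CC[C@@]2(C)CCc3cc(O[Si](C)(C)C(C)(C)C)c(C)c(C)c3O2
F3 | step 19 | tert-butyl({(2S)-2-[(3E,7E)-10-iodo-4,8-dimethyldeca-3,7-dien-1-yl]-2,7,8-trimethylchroman-6-yl}oxy)dimethylsilane | ICC/C(C)=C/CC/C(C)=C/CC[C@@]1(C)CCc2cc(O[Si](C)(C)C(C)(C)C)c(C)c(C)c2O1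
F4 | step 19 | lithium 9-{(3E,7E)-10-[(2S)-6-{[tert-butyl(dimethyl)silyl]oxy}-2,7,8-trimethylchroman-2-yl]-3,7-dimethyldeca-3,7-dien-1-yl}-9-methoxy-9-borabicyclo[3.3.1]nonan-9-uide | [Li+].CO[B-]1(CC/C(C)=C/CC/C(C)=C/CC[C@@]2(C)CCc3cc(O[Si](C)(C)C(C)(C)C)c(C)c(C)c3O2)C4CCCC1CCC4
F5 | step 18 | (1E,5E,9E,12Z,14S,17E)-1-iodo-2,6,10,14,18,22-hexamethyl-12-(triethoxysilyl)tricosa-1,5,9,12,17,21-hexaen-14-ol | CC(C)=CCC/C(C)=C/CC[C@](C)(O)/C=C(/C/C(C)=C/CC/C(C)=C/CC/C(C)=C/I)[Si](OCC)(OCC)OCC
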